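**Retrosynthetic overview**
- Target 14 ⇐ reductive removal of two camphorsultam auxiliaries from the all-trans THF-3,4-dicarbonyl bis-sultam 13 (C9/C9' at the acyl level).
- 13 ⇐ one-pot oxidative C8–C8' radical dimerisation of N-sinapoyl sultam 9, water capture by the bis-quinone methide, and oxa-1,6-ring closure, as in the plant pathway. This step forms the only new ring (the THF), one C–C bond, two C–O bonds and all four stereocentres.
- 9 ⇐ Wittig olefination of syringaldehyde with the ylide from N-bromoacetyl sultam 4; 4 ⇐ sultam 1 + bromoacetyl bromide.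
- Numbering: C7 = benzylic carbon, C8 = carbon alpha to the carbonyl of each C6–C3 unit; these become C2/C5 and C3/C4 of the THF.

Assumption: N-acyl (2S)-bornane-10,2-sultams are taken to react at C-alpha from the same face in this radical coupling as in their thermal and radical additions, which leads to the enantiomer drawn; if the major dimer proves antipodal, (1S)-(−)-2,10-camphorsultam replaces 1 with no other change.

**Step 1**
Reactants: 1 (1R)-(+)-2,10-camphorsultam [(2S)-bornane-10,2-sultam]; 2 bromoacetyl bromide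
Product: 4 (2S)-N-(bromoacetyl)bornane-10,2-sultam, via sodium sultamide 3 (not isolated)
Conditions: NaH, THF, 0 °C; then 2, 0 °C → rt
Reagents that add atoms: none
Why: N-acylation of the sodium sulfonamide by the acyl bromide, which is far more electrophilic than the alkyl bromide; no stereocentre is touched.

**Step 2**
Reactants: 4 (2S)-N-(bromoacetyl)bornane-10,2-sultam; 5 triphenylphosphine; 6 syringaldehyde (4-hydroxy-3,5-dimethoxybenzaldehyde)
Product: 9 (2S)-N-[(2E)-3-(4-hydroxy-3,5-dimethoxyphenyl)prop-2-enoyl]bornane-10,2-sultam (N-sinapoyl sultam), via phosphonium bromide 7 (not isolated), via stabilised ylide 8 (not isolated)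
Conditions: PPh3, PhMe, 50 °C; 1 M aq. NaOH/CH2Cl2, 0 °C; then 6, PhMe, 90 °C
Reagents that add atoms: none
Why: SN2 quaternisation, deprotonation and Wittig olefination, in which the acyl-stabilised ylide gives the E-alkene and, as with other unprotected hydroxybenzaldehydes, is not shut down by the free phenol.

**Step 3**
Reactants: 9 N-sinapoyl sultam (two molecules)
Product: 13 (2S,3S,4S,5S)-2,5-bis(4-hydroxy-3,5-dimethoxyphenyl)tetrahydrofuran-3,4-dicarbonyl bis[(2S)-bornane-10,2-sultam] (all-trans bis-imide), via phenoxyl radical 10 (not isolated), via bis-quinone methide 11 (not isolated), via hydroxy quinone methide 12 (not isolated)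
Conditions: FeCl3·6H2O (1.1 equiv per phenol, added slowly), acetone–H2O 3:1, N2, 0 °C → rt, 12 h
Reagents that add atoms: water (O)
Why: Proposed new method: one-electron oxidation by trivalent iron gives phenoxyl radical 10 with spin at C8, two radicals join C8–C8' through the C8 Si faces left open by the (2S)-sultam (C=O anti to SO2, s-cis enoyl, like–like pairing of identical auxiliaries) to give the C2-symmetric bis-quinone methide 11, acid-assisted water addition at C7 gives 12 and 5-exo oxa-1,6-addition of the new benzylic OH onto the second quinone methide closes the THF ring, the p-hydroxybenzylic ether carbons equilibrating in the HCl-containing medium to place C2/C5 trans to the fixed C3/C4 carbonyls, while minor diastereomers are removed on silica or by crystallisation because the auxiliary is still attached; the closest known reaction types are the FeCl3 or peroxidase 8–8 dehydrodimerisation of sinapate esters and sinapyl acetate with water capture to 2,5-diaryltetrahydrofurans and the auxiliary-controlled oxidative 8–5 coupling of N-feruloyl camphorsultam.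

**Step 4**
Reactants: 13 all-trans THF bis-imide
Product: 14 huazhongilexin, (2S,3R,4R,5S)-2,5-bis(4-hydroxy-3,5-dimethoxyphenyl)-3,4-bis(hydroxymethyl)tetrahydrofuran
Conditions: LiAlH4 (excess), THF, 0 °C → rt; aq. KNaC4H4O6 work-up
Reagents that add atoms: none
Why: Standard reductive cleavage of N-acyl sultams to primary alcohols with release of the auxiliary, in which the benzylic ethers are inert to hydride and no centre is inverted, so (2S,3S,4S,5S)-13 maps onto (2S,3R,4R,5S)-14 (the change of descriptor at C3/C4 is only a change of CIP priority).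

**Compound list**
1 | (1R)-(+)-2,10-camphorsultam, (2S)-bornane-10,2-sultam | N1[C@H]2C[C@@H]3CC[C@@]2(CS1(=O)=O)C3(C)C | starting material
2 | bromoacetyl bromide | O=C(Br)CBr | starting material
3 | sodium salt of sultam 1 (sodium sultamide) | [Na+].[N-]1[C@H]2C[C@@H]3CC[C@@]2(CS1(=O)=O)C3(C)C | intermediate
4 | (2S)-N-(bromoacetyl)bornane-10,2-sultam | O=C(CBr)N1[C@H]2C[C@@H]3CC[C@@]2(CS1(=O)=O)C3(C)C | intermediate
5 | triphenylphosphine | c1ccc(cc1)P(c1ccccc1)c1ccccc1 | starting material
6 | syringaldehyde | COc1cc(C=O)cc(OC)c1O | starting material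
7 | [2-oxo-2-((2S)-bornane-10,2-sultam-N-yl)ethyl]triphenylphosphonium bromide | [Br-].O=C(C[P+](c1ccccc1)(c1ccccc1)c1ccccc1)N1[C@H]2C[C@@H]3CC[C@@]2(CS1(=O)=O)C3(C)C | intermediate
8 | (2S)-N-[(triphenylphosphoranylidene)acetyl]bornane-10,2-sultam (stabilised ylide) | O=C(C=P(c1ccccc1)(c1ccccc1)c1ccccc1)N1[C@H]2C[C@@H]3CC[C@@]2(CS1(=O)=O)C3(C)C | intermediate
9 | (2S)-N-[(2E)-3-(4-hydroxy-3,5-dimethoxyphenyl)prop-2-enoyl]bornane-10,2-sultam (N-sinapoyl sultam) | COc1cc(/C=C/C(=O)N2[C@H]3C[C@@H]4CC[C@@]3(CS2(=O)=O)C4(C)C)cc(OC)c1O | intermediate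
10 | phenoxyl radical of 9 | COc1cc(/C=C/C(=O)N2[C@H]3C[C@@H]4CC[C@@]3(CS2(=O)=O)C4(C)C)cc(OC)c1[O] | intermediate
11 | (2R,3R)-2,3-bis[(3,5-dimethoxy-4-oxocyclohexa-2,5-dien-1-ylidene)methyl]butanedioyl bis[(2S)-bornane-10,2-sultam] (bis-quinone methide) | COC1=CC(=C[C@@H](C(=O)N2[C@H]3C[C@@H]4CC[C@@]3(CS2(=O)=O)C4(C)C)[C@H](C(=O)N2[C@H]3C[C@@H]4CC[C@@]3(CS2(=O)=O)C4(C)C)C=C2C=C(OC)C(=O)C(OC)=C2)C=C(OC)C1=O | intermediate
12 | mono-hydrated bis-quinone methide: C7 benzylic alcohol (syringyl carbinol) on one unit, quinone methide on the other, bis-sultam imide | COc1cc([C@@H](O)[C@@H](C(=O)N2[C@H]3C[C@@H]4CC[C@@]3(CS2(=O)=O)C4(C)C)[C@H](C(=O)N2[C@H]3C[C@@H]4CC[C@@]3(CS2(=O)=O)C4(C)C)C=C2C=C(OC)C(=O)C(OC)=C2)cc(OC)c1O | intermediate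
13 | (2S,3S,4S,5S)-2,5-bis(4-hydroxy-3,5-dimethoxyphenyl)tetrahydrofuran-3,4-dicarbonyl bis[(2S)-bornane-10,2-sultam], all-trans | COc1cc([C@H]2O[C@H](c3cc(OC)c(O)c(OC)c3)[C@@H](C(=O)N4[C@H]5C[C@@H]6CC[C@@]5(CS4(=O)=O)C6(C)C)[C@@H]2C(=O)N7[C@H]8C[C@@H]9CC[C@@]8(CS7(=O)=O)C9(C)C)cc(OC)c1O | intermediate
14 | huazhongilexin, (2S,3R,4R,5S)-2,5-bis(4-hydroxy-3,5-dimethoxyphenyl)-3,4-bis(hydroxymethyl)tetrahydrofuran, all-trans | COc1cc([C@H]2O[C@H](c3cc(OC)c(O)c(OC)c3)[C@@H](CO)[C@@H]2CO)cc(OC)c1O | target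

**Total step count:** 4. **Longest linear sequence:** 4 (1 → 4 → 9 → 13 → 14).

**Steps most likely to fail, with fallbacks**

Step 3 (oxidative dimerisation–hydration cascade). The risks are insufficient or reversed facial control in the radical coupling, loss of the acidic C8–H from the bis-quinone methide (giving arylidene or aryldihydronaphthalene products), and competing 8–O–4 coupling. The fallback sets out from 9 and comes back at 14. It makes the C8–C8' bond by auxiliary-controlled enolate coupling and moves the quinone methide ring closure to the alcohol oxidation level, where no acidic C8–H exists. Hydrogenation of 9 (H2, Pd/C, EtOAc) gives the saturated imide (2S)-N-[3-(4-hydroxy-3,5-dimethoxyphenyl)propanoyl]bornane-10,2-sultam F1. Silylation (TBSCl, imidazole, DMF) gives its aryl TBS ether F2. Oxidative homocoupling of the sodium enolate of F2 (NaN(SiMe3)2, THF, −78 °C, then CuCl2) gives the (2R,3R)-2,3-dibenzylsuccinyl bis-sultam F3, each enolate reacting on the face left open by the sultam. LiAlH4 in THF gives the (2R,3R)-2,3-dibenzylbutane-1,4-diol bis-TBS ether F4 and returns 1. Ac2O/pyridine gives the diacetate F5, and Bu4NF/AcOH frees the phenols to give the bis-phenol diacetate F6. DDQ (2.2 equiv) in dioxane–H2O then oxidises each 4-hydroxybenzyl position in turn to a quinone methide; water adds to the first, and the resulting benzylic alcohol closes onto the second, giving the all-trans THF diacetate F7. K2CO3 in MeOH removes the acetates and gives 14.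

Step 4 (double reductive cleavage). The risks are incomplete reduction of two hindered imides as insoluble aluminium phenoxides, or base-induced opening of the ring next to the carbonyls. The fallback sets out from 13 and comes back at 14, separating cleavage from reduction. LiOH/H2O2 in THF–H2O at 0 °C hydrolyses both imides to the (2S,3S,4S,5S)-2,5-diaryltetrahydrofuran-3,4-dicarboxylic acid F8 and returns 1; this ring system is expected to tolerate cold aqueous alkali. BH3·SMe2 in THF (0 °C → rt, excess to cover the phenols) then reduces the diacid to 14 under non-basic conditions.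

Step 2 (telescoped Wittig with a free phenol). The risks are a sluggish reaction because the acidic phenol protonates part of the ylide, or damage to the imide during ylide generation. The fallback sets out from 1 and comes back at 9, forming the aryl–vinyl bond instead of the C7=C8 bond. NaH and acryloyl chloride in PhMe give (2S)-N-acryloylbornane-10,2-sultam F9. Heck arylation of F9 with 4-bromo-2,6-dimethoxyphenol F10 (a catalogue compound; Pd(OAc)2, P(o-tol)3, NaOAc, DMF, 100 °C) gives 9 as the E-isomer.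

**Further compounds**
F1 | step 3 | (2S)-N-[3-(4-hydroxy-3,5-dimethoxyphenyl)propanoyl]bornane-10,2-sultam | COc1cc(CCC(=O)N2[C@H]3C[C@@H]4CC[C@@]3(CS2(=O)=O)C4(C)C)cc(OC)c1O
F2 | step 3 | (2S)-N-[3-(4-(tert-butyldimethylsilyloxy)-3,5-dimethoxyphenyl)propanoyl]bornane-10,2-sultam | COc1cc(CCC(=O)N2[C@H]3C[C@@H]4CC[C@@]3(CS2(=O)=O)C4(C)C)cc(OC)c1O[Si](C)(C)C(C)(C)C
F3 | step 3 | (2R,3R)-2,3-bis[(4-(tert-butyldimethylsilyloxy)-3,5-dimethoxyphenyl)methyl]butanedioyl bis[(2S)-bornane-10,2-sultam] | COc1cc(C[C@@H](C(=O)N2[C@H]3C[C@@H]4CC[C@@]3(CS2(=O)=O)C4(C)C)[C@H](C(=O)N2[C@H]3C[C@@H]4CC[C@@]3(CS2(=O)=O)C4(C)C)Cc2cc(OC)c(O[Si](C)(C)C(C)(C)C)c(OC)c2)cc(OC)c1O[Si](C)(C)C(C)(C)C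
F4 | step 3 | (2R,3R)-2,3-bis[(4-(tert-butyldimethylsilyloxy)-3,5-dimethoxyphenyl)methyl]butane-1,4-diol | COc1cc(C[C@@H](CO)[C@H](CO)Cc2cc(OC)c(O[Si](C)(C)C(C)(C)C)c(OC)c2)cc(OC)c1O[Si](C)(C)C(C)(C)C
F5 | step 3 | (2R,3R)-2,3-bis[(4-(tert-butyldimethylsilyloxy)-3,5-dimethoxyphenyl)methyl]butane-1,4-diyl diacetate | COc1cc(C[C@@H](COC(C)=O)[C@H](COC(C)=O)Cc2cc(OC)c(O[Si](C)(C)C(C)(C)C)c(OC)c2)cc(OC)c1O[Si](C)(C)C(C)(C)C
F6 | step 3 | (2R,3R)-2,3-bis[(4-hydroxy-3,5-dimethoxyphenyl)methyl]butane-1,4-diyl diacetate | COc1cc(C[C@@H](COC(C)=O)[C@H](COC(C)=O)Cc2cc(OC)c(O)c(OC)c2)cc(OC)c1O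
F7 | step 3 | (2S,3R,4R,5S)-2,5-bis(4-hydroxy-3,5-dimethoxyphenyl)-3,4-bis(acetoxymethyl)tetrahydrofuran | COc1cc([C@H]2O[C@H](c3cc(OC)c(O)c(OC)c3)[C@@H](COC(C)=O)[C@@H]2COC(C)=O)cc(OC)c1O
F8 | step 4 | (2S,3S,4S,5S)-2,5-bis(4-hydroxy-3,5-dimethoxyphenyl)tetrahydrofuran-3,4-dicarboxylic acid | COc1cc([C@H]2O[C@H](c3cc(OC)c(O)c(OC)c3)[C@@H](C(=O)O)[C@@H]2C(=O)O)cc(OC)c1O
F9 | step 2 | (2S)-N-acryloylbornane-10,2-sultam | C=CC(=O)N1[C@H]2C[C@@H]3CC[C@@]2(CS1(=O)=O)C3(C)C
F10 | step 2 | 4-bromo-2,6-dimethoxyphenol | COc1cc(Br)cc(OC)c1O
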